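**Plan**
- Retrosynthetic cuts, in order: the five O-benzyl groups and the O5 acetyl; then ring A bonds C5–C6 and C3–C4; then the A–B and B–C aryl ester C(=O)–O bonds.
- Enabling feature: in ring A the adjacent oxygen-bearing carbons C4 and C5 lie between C3–H and C6–CH3. C4–C5 is therefore a glycolate-derived two-carbon unit, and C3–C2(O)–C1(CO2Ar)–C6(CH3) maps onto C3–C4–C5–C6 of a 4-alkoxy-6-methyl-2-pyrone-5-carboxylate.
- Forward order: rings B and C both come from orsellinic acid and are joined first. The preformed pyrone acid is then esterified onto ring B O4. Ring A is built last, on the didepside, by pyrone/ketene acetal [4+2] with loss of CO2 and trimethylsilanol.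
- The cycloaddition delivers O2 as a benzyl ether, O4 as a free phenol and O5 as a TBS ether, so the acetate can be placed on O5 alone. Global hydrogenolysis ends the route.
- Stereochemistry: the target has no stereocentre, and those of the bridged adduct vanish on aromatisation.

Key step: step 14

Remark: each benzenoid ring is numbered from the carboxyl-bearing carbon (C1; oxygen on C2 and C4, methyl on C6). The pyrone is numbered O1, C2(=O), C3 to C6. Bn = benzyl, TBS = tert-butyldimethylsilyl, TMS = trimethylsilyl. Compounds 1, 10, 11 and 16 are taken as commercial.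

Step 1
Reactants: 1 orsellinic acid (2,4-dihydroxy-6-methylbenzoic acid)
Product: 2 allyl 4-(allyloxy)-2-hydroxy-6-methylbenzoate
Conditions: allyl bromide (2.1 equiv), K2CO3 (2.2 equiv), DMF, rt
Reagents that add atoms: allyl bromide, C=CCBr
Why: Carboxylate alkylation plus Williamson etherification; the carboxylate and the unchelated O4 phenol react, while O2–H is held in a hydrogen bond to the new ester carbonyl and should stay free with two equivalents of halide at room temperature.

Step 2
Reactants: 2 allyl 4-(allyloxy)-2-hydroxy-6-methylbenzoate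
Product: 3 allyl 4-(allyloxy)-2-(benzyloxy)-6-methylbenzoate
Conditions: BnBr (1.3 equiv), K2CO3, DMF, 60 °C
Reagents that add atoms: benzyl bromide, BrCc1ccccc1
Why: Williamson etherification of the chelated phenol needs only warming with excess halide, and both allyl groups are inert to carbonate and far below the temperature of a Claisen rearrangement.

Step 3
Reactants: 3 allyl 4-(allyloxy)-2-(benzyloxy)-6-methylbenzoate
Product: 4 2-(benzyloxy)-4-hydroxy-6-methylbenzoic acid
Conditions: Pd(PPh3)4 (5 mol %), morpholine (6 equiv), THF, rt; dilute acid work-up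
Reagents that add atoms: none
Why: Tsuji–Trost deallylation; zerovalent palladium ionises both the allyl ester and the allyl aryl ether to π-allyl complexes that morpholine traps irreversibly, and the benzyl ether is not touched.

Step 4
Reactants: 4 2-(benzyloxy)-4-hydroxy-6-methylbenzoic acid
Product: 5 benzyl 2-(benzyloxy)-4-hydroxy-6-methylbenzoate (ring C phenol)
Conditions: BnBr (1.0 equiv), KHCO3 (1.1 equiv), DMF, rt
Reagents that add atoms: benzyl bromide, BrCc1ccccc1
Why: SN2 alkylation of the carboxylate; hydrogencarbonate deprotonates only the acid, so the C4 phenol should remain free, as is usual for benzyl esters of resorcylic acids.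

Step 5
Reactants: 4 2-(benzyloxy)-4-hydroxy-6-methylbenzoic acid
Product: 7 2-(benzyloxy)-4-(tert-butyldimethylsilyloxy)-6-methylbenzoic acid (ring B acid), via bis-silylated ester 6 (not isolated)
Conditions: TBSCl (2.3 equiv), imidazole, DMF, rt; then AcOH–THF–H2O (3:1:1), rt
Reagents that add atoms: tert-butyldimethylsilyl chloride, CC(C)(C)[Si](C)(C)Cl
Why: Silylation of both acidic hydroxyls followed by selective hydrolysis of the more labile silyl ester; aryl TBS ethers tolerate aqueous acetic acid, whereas carbonate in methanol would endanger this para-acyl phenol ether.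

Step 6
Reactants: 7 2-(benzyloxy)-4-(tert-butyldimethylsilyloxy)-6-methylbenzoic acid; 5 benzyl 2-(benzyloxy)-4-hydroxy-6-methylbenzoate
Product: 8 benzyl 2-(benzyloxy)-4-{[2-(benzyloxy)-4-(tert-butyldimethylsilyloxy)-6-methylbenzoyl]oxy}-6-methylbenzoate (O4-silylated B–C didepside)
Conditions: DCC, DMAP (0.3 equiv), CH2Cl2, 0 °C to rt
Reagents that add atoms: none
Why: Steglich esterification, the standard depside coupling; 5 offers a single free hydroxyl and DMAP should carry the 2,6-disubstituted acyl group past N-acylurea formation.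

Step 7
Reactants: 8 O4-silylated B–C didepside
Product: 9 benzyl 2-(benzyloxy)-4-{[2-(benzyloxy)-4-hydroxy-6-methylbenzoyl]oxy}-6-methylbenzoate (B–C didepside phenol)
Conditions: HF·pyridine, THF–pyridine, 0 °C
Reagents that add atoms: none
Why: Fluoride-induced Si–O cleavage under weakly acidic conditions, which avoids a free phenoxide and so protects the depside bond from transesterification.

Step 8
Reactants: 10 malonyl dichloride; 11 allyl acetoacetate
Product: 12 allyl 4-hydroxy-6-methyl-2-oxo-2H-pyran-5-carboxylate
Conditions: CH2Cl2 (concentrated), rt to 40 °C, slow N2 sweep to remove HCl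
Reagents that add atoms: none
Why: Cyclocondensation of a malonyl bis-electrophile with a β-keto ester (C-acylation at the α-carbon, O-acylation of the ketone enol) is the known entry to 4-hydroxy-6-methyl-2-pyrone-5-carboxylates, and the allyl ester is chosen because it withstands the two equivalents of HCl that would cleave an acid-labile ester.

Step 9
Reactants: 12 allyl 4-hydroxy-6-methyl-2-oxo-2H-pyran-5-carboxylate
Product: 13 allyl 4-(benzyloxy)-6-methyl-2-oxo-2H-pyran-5-carboxylate
Conditions: BnOH, PPh3, DIAD, THF, 0 °C to rt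
Reagents that add atoms: benzyl alcohol, OCc1ccccc1
Why: Mitsunobu etherification alkylates the acidic vinylogous-acid hydroxyl on O4 and avoids the C3-benzylation and 2-alkoxy-4-pyrone formation that accompany benzyl halide with base.

Step 10
Reactants: 13 allyl 4-(benzyloxy)-6-methyl-2-oxo-2H-pyran-5-carboxylate
Product: 14 4-(benzyloxy)-6-methyl-2-oxo-2H-pyran-5-carboxylic acid
Conditions: Pd(PPh3)4 (3 mol %), HCO2H, Et3N, THF, rt to 40 °C; dilute acid work-up
Reagents that add atoms: none
Why: Tsuji–Trost-type hydrogenolysis of the allyl ester with formate as hydride donor gives the acid, propene and CO2 without a nucleophilic amine that could add to pyrone C4 or C6.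

Step 11
Reactants: 14 4-(benzyloxy)-6-methyl-2-oxo-2H-pyran-5-carboxylic acid; 9 B–C didepside phenol
Product: 15 pyrone didepside, the 4-(benzyloxy)-6-methyl-2-oxo-2H-pyran-5-carboxylate ester of ring B O4 of 9
Conditions: DCC, DMAP (0.2 equiv), CH2Cl2, 0 °C to rt
Reagents that add atoms: none
Why: Steglich esterification on the single free hydroxyl of 9; the acid has no β-keto tautomer and should be activated without decarboxylation, and the aryl ester formed is a stronger acceptor than an alkyl ester, which serves the cycloaddition.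

Step 12
Reactants: 16 glycolic acid
Product: 18 (tert-butyldimethylsilyloxy)acetic acid, via silyl ester 17 (not isolated)
Conditions: TBSCl (2.2 equiv), imidazole, DMF, rt; then K2CO3, MeOH–THF–H2O, rt; aq. KHSO4 to pH 4
Reagents that add atoms: tert-butyldimethylsilyl chloride, CC(C)(C)[Si](C)(C)Cl
Why: Exhaustive silylation followed by carbonate-mediated hydrolysis of the silyl ester is a standard route to O-silylated hydroxy acids, since an alkyl TBS ether is stable to aqueous carbonate.

Step 13
Reactants: 18 (tert-butyldimethylsilyloxy)acetic acid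
Product: 20 2-(tert-butyldimethylsilyloxy)-1,1-bis(trimethylsilyloxy)ethene, via trimethylsilyl ester 19 (not isolated)
Conditions: LiHMDS (1.05 equiv) then TMSCl (1.1 equiv), THF, 0 °C; LiHMDS (1.1 equiv), −78 °C, then TMSCl (1.2 equiv), −78 °C to rt; pentane, filtration, bulb-to-bulb distillation
Reagents that add atoms: trimethylsilyl chloride, C[Si](C)(C)Cl
Why: Silyl ester formation and O-silylation of its lithium enolate is the standard preparation of bis(trimethylsilyl) ketene acetals, tris(trimethylsilyloxy)ethene included, and two identical acetal oxygens leave no alkene geometry to control.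

Step 14
Reactants: 15 pyrone didepside; 20 2-(tert-butyldimethylsilyloxy)-1,1-bis(trimethylsilyloxy)ethene
Product: 24 protected tridepside whose ring A is 2-(benzyloxy)-5-(tert-butyldimethylsilyloxy)-4-hydroxy-6-methylbenzoyl on ring B O4, via bicyclic lactone adduct 21 (not isolated), via bis(trimethylsilyloxy)cyclohexadiene 22 (not isolated), via aryl trimethylsilyl ether 23 (not isolated)
Conditions: 20 (4 equiv), toluene (about 1 M), 120 °C, sealed tube, Ar; then aq. citric acid, THF, rt
Reagents that add atoms: none
Why: The trioxygenated alkene 20 adds across C3 and C6 of the pyrone, whose LUMO is lowered by the lactone and the C5 aryl ester, in an inverse-electron-demand Diels–Alder reaction (strongly asynchronous, or stepwise by Michael attack at C6 and closure of C3 onto the silyloxycarbenium carbon) to give bridged lactone 21; cycloreversion expels CO2 to give 22, loss of Me3SiOH from the C4 acetal carbon and C5–H aromatises it to 23, and the citric acid work-up hydrolyses the labile aryl TMS ether while the hindered TBS ether stays. The closest known reactions are the cycloaddition, decarboxylation and elimination sequences of 2-pyrone-5-carboxylates and 2-pyrone-3-carboxylates with 1,1-dimethoxyethene and 1,1,2-trimethoxyethene, which give alkoxy- and 1,2-dialkoxyarenes. Ring A closes in an intermolecular [4+2] mode that forms C5–C6 and C3–C4 in one operation, and the carbocycle is released by retro-[4+2] loss of the O1–C2 bridge. The three stereocentres of 21 and the single one of 22 are uncontrolled and irrelevant, because all become sp2 carbons. The step needs the CH(OTBS) terminus to bond to pyrone C6: C6 is the β-carbon of the aryl acrylate unit and the δ-carbon of the dienolide, while the 4-benzyloxy group makes C3 the electron-rich end, so this donor costs rate but reinforces the polarity match with the nucleophilic CH terminus of 20. O5 cannot be lost because only C5 carries hydrogen and only C4 carries a leaving group next to it, and even hydrolysis of the C4 bis(silyloxy) carbon to a dienone would tautomerise to the same phenol 24.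

Step 15
Reactants: 24 protected tridepside (O4 free and O5 TBS)
Product: 25 protected tridepside whose ring A is 2,4-bis(benzyloxy)-5-(tert-butyldimethylsilyloxy)-6-methylbenzoyl
Conditions: BnOH, PPh3, DIAD, THF, 0 °C to rt
Reagents that add atoms: benzyl alcohol, OCc1ccccc1
Why: Mitsunobu etherification of the acidic para-acyl phenol under essentially neutral conditions forms no long-lived phenoxide, which should suppress O5-to-O4 silyl migration and attack on the depside esters.

Step 16
Reactants: 25 protected tridepside (O5 TBS)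
Product: 26 protected tridepside whose ring A is 2,4-bis(benzyloxy)-5-hydroxy-6-methylbenzoyl
Conditions: HF·pyridine, THF–pyridine, 0 °C to rt
Reagents that add atoms: none
Why: Fluoride-driven cleavage of the last silyl ether under weakly acidic conditions leaves the benzyl ethers, the benzyl ester and both depside bonds untouched.

Step 17
Reactants: 26 protected tridepside (O5 free)
Product: 27 protected tridepside whose ring A is 5-acetoxy-2,4-bis(benzyloxy)-6-methylbenzoyl
Conditions: Ac2O, pyridine, DMAP (cat.), CH2Cl2, 0 °C to rt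
Reagents that add atoms: acetic anhydride, CC(=O)OC(C)=O
Why: DMAP-catalysed acetylation of the only free hydroxyl in the molecule, so the acetate can only end up on O5 despite its two ortho neighbours.

Step 18
Reactants: 27 protected tridepside (O5 acetate)
Product: 28 target CNP0154030.0, 4-{[4-{[5-acetoxy-2,4-dihydroxy-6-methylbenzoyl]oxy}-2-hydroxy-6-methylbenzoyl]oxy}-2-hydroxy-6-methylbenzoic acid
Conditions: H2 (1 atm), 10% Pd/C, EtOAc–THF, rt
Reagents that add atoms: none
Why: Hydrogenolysis of four benzyl ethers and one benzyl ester in a neutral aprotic medium is the usual last step of depside syntheses; aryl esters and the acetate are inert, the absence of base or alcohol should prevent acetyl migration or solvolysis, and the ester of the less acidic O5 phenol is also the electronically preferred position.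

**Compound list**
1 | orsellinic acid | Cc1cc(O)cc(O)c1C(=O)O | starting material
2 | allyl 4-(allyloxy)-2-hydroxy-6-methylbenzoate | C=CCOC(=O)c1c(C)cc(OCC=C)cc1O | intermediate
3 | allyl 4-(allyloxy)-2-(benzyloxy)-6-methylbenzoate | C=CCOC(=O)c1c(C)cc(OCC=C)cc1OCc1ccccc1 | intermediate
4 | 2-(benzyloxy)-4-hydroxy-6-methylbenzoic acid | Cc1cc(O)cc(OCc2ccccc2)c1C(=O)O | intermediate
5 | benzyl 2-(benzyloxy)-4-hydroxy-6-methylbenzoate | Cc1cc(O)cc(OCc2ccccc2)c1C(=O)OCc1ccccc1 | intermediate
6 | tert-butyldimethylsilyl 2-(benzyloxy)-4-(tert-butyldimethylsilyloxy)-6-methylbenzoate (not isolated) | Cc1cc(O[Si](C)(C)C(C)(C)C)cc(OCc2ccccc2)c1C(=O)O[Si](C)(C)C(C)(C)C | intermediate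
7 | 2-(benzyloxy)-4-(tert-butyldimethylsilyloxy)-6-methylbenzoic acid | Cc1cc(O[Si](C)(C)C(C)(C)C)cc(OCc2ccccc2)c1C(=O)O | intermediate
8 | O4-silylated B–C didepside | Cc1cc(O[Si](C)(C)C(C)(C)C)cc(OCc2ccccc2)c1C(=O)Oc1cc(C)c(C(=O)OCc2ccccc2)c(OCc2ccccc2)c1 | intermediate
9 | B–C didepside phenol | Cc1cc(O)cc(OCc2ccccc2)c1C(=O)Oc1cc(C)c(C(=O)OCc2ccccc2)c(OCc2ccccc2)c1 | intermediate
10 | malonyl dichloride | O=C(Cl)CC(=O)Cl | starting material
11 | allyl acetoacetate | CC(=O)CC(=O)OCC=C | starting material
12 | allyl 4-hydroxy-6-methyl-2-oxo-2H-pyran-5-carboxylate | CC1=C(C(=O)OCC=C)C(O)=CC(=O)O1 | intermediate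
13 | allyl 4-(benzyloxy)-6-methyl-2-oxo-2H-pyran-5-carboxylate | CC1=C(C(=O)OCC=C)C(OCc2ccccc2)=CC(=O)O1 | intermediate
14 | 4-(benzyloxy)-6-methyl-2-oxo-2H-pyran-5-carboxylic acid | CC1=C(C(=O)O)C(OCc2ccccc2)=CC(=O)O1 | intermediate
15 | pyrone didepside (key-step precursor) | CC1=C(C(=O)Oc2cc(C)c(C(=O)Oc3cc(C)c(C(=O)OCc4ccccc4)c(OCc4ccccc4)c3)c(OCc3ccccc3)c2)C(OCc2ccccc2)=CC(=O)O1 | intermediate
16 | glycolic acid | OCC(=O)O | starting material
17 | tert-butyldimethylsilyl (tert-butyldimethylsilyloxy)acetate (not isolated) | CC(C)(C)[Si](C)(C)OCC(=O)O[Si](C)(C)C(C)(C)C | intermediate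
18 | (tert-butyldimethylsilyloxy)acetic acid | CC(C)(C)[Si](C)(C)OCC(=O)O | intermediate
19 | trimethylsilyl (tert-butyldimethylsilyloxy)acetate (not isolated) | CC(C)(C)[Si](C)(C)OCC(=O)O[Si](C)(C)C | intermediate
20 | 2-(tert-butyldimethylsilyloxy)-1,1-bis(trimethylsilyloxy)ethene | CC(C)(C)[Si](C)(C)OC=C(O[Si](C)(C)C)O[Si](C)(C)C | intermediate
21 | 2-oxabicyclo[2.2.2]oct-5-en-3-one adduct (racemic, endo/exo undefined, not isolated) | CC12OC(=O)C(C(OCc3ccccc3)=C1C(=O)Oc3cc(C)c(C(=O)Oc4cc(C)c(C(=O)OCc5ccccc5)c(OCc5ccccc5)c4)c(OCc4ccccc4)c3)C(O[Si](C)(C)C)(O[Si](C)(C)C)C2O[Si](C)(C)C(C)(C)C | intermediate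
22 | 4,4-bis(trimethylsilyloxy)cyclohexa-1,5-diene after CO2 loss, ring A numbering (racemic, not isolated) | CC1=C(C(=O)Oc2cc(C)c(C(=O)Oc3cc(C)c(C(=O)OCc4ccccc4)c(OCc4ccccc4)c3)c(OCc3ccccc3)c2)C(OCc2ccccc2)=CC(O[Si](C)(C)C)(O[Si](C)(C)C)C1O[Si](C)(C)C(C)(C)C | intermediate
23 | tridepside with O4 TMS and O5 TBS (not isolated) | Cc1c(O[Si](C)(C)C(C)(C)C)c(O[Si](C)(C)C)cc(OCc2ccccc2)c1C(=O)Oc1cc(C)c(C(=O)Oc2cc(C)c(C(=O)OCc3ccccc3)c(OCc3ccccc3)c2)c(OCc2ccccc2)c1 | intermediate
24 | tridepside with O4 free and O5 TBS (key-step product) | Cc1c(O[Si](C)(C)C(C)(C)C)c(O)cc(OCc2ccccc2)c1C(=O)Oc1cc(C)c(C(=O)Oc2cc(C)c(C(=O)OCc3ccccc3)c(OCc3ccccc3)c2)c(OCc2ccccc2)c1 | intermediate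
25 | tridepside with O4 benzyl and O5 TBS | Cc1c(O[Si](C)(C)C(C)(C)C)c(OCc2ccccc2)cc(OCc2ccccc2)c1C(=O)Oc1cc(C)c(C(=O)Oc2cc(C)c(C(=O)OCc3ccccc3)c(OCc3ccccc3)c2)c(OCc2ccccc2)c1 | intermediate
26 | tridepside with O4 benzyl and O5 free | Cc1c(O)c(OCc2ccccc2)cc(OCc2ccccc2)c1C(=O)Oc1cc(C)c(C(=O)Oc2cc(C)c(C(=O)OCc3ccccc3)c(OCc3ccccc3)c2)c(OCc2ccccc2)c1 | intermediate
27 | tridepside with O4 benzyl and O5 acetyl | Cc1c(OC(C)=O)c(OCc2ccccc2)cc(OCc2ccccc2)c1C(=O)Oc1cc(C)c(C(=O)Oc2cc(C)c(C(=O)OCc3ccccc3)c(OCc3ccccc3)c2)c(OCc2ccccc2)c1 | intermediate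
28 | CNP0154030.0 | CC(=O)Oc1c(O)cc(O)c(C(=O)Oc2cc(C)c(C(=O)Oc3cc(C)c(C(=O)O)c(O)c3)c(O)c2)c1C | target

**Step count**
- Total steps: 18.
- Longest linear sequence: 12 steps (1, 2, 3, 5, 6, 7, 11, 14, 15, 16, 17, 18).

**Steps most likely to fail**

Step 14. The donor-substituted, C6-methylated pyrone may react so slowly that thermal decay or protonation of the ketene acetal outruns the cycloaddition. Attack at C6 may also be followed by opening of the lactone instead of closure at C3.

The fallback builds ring A by arene chemistry, starting from 1.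
- Exhaustive benzylation (BnBr, K2CO3, DMF, 60 °C) gives benzyl 2,4-bis(benzyloxy)-6-methylbenzoate F1.
- NBS in MeCN brominates C5, which is para to O2, ortho to O4 and not squeezed between two benzyloxy groups. This gives benzyl 2,4-bis(benzyloxy)-5-bromo-6-methylbenzoate F2.
- Palladium-catalysed hydroxylation (Pd2(dba)3, tBuXPhos, KOH, dioxane–H2O, 100 °C) gives benzyl 2,4-bis(benzyloxy)-5-hydroxy-6-methylbenzoate F3.
- KOH in aqueous DMSO cleaves the hindered ester to 2,4-bis(benzyloxy)-5-hydroxy-6-methylbenzoic acid F4.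
- Ac2O in pyridine with aqueous work-up gives 5-acetoxy-2,4-bis(benzyloxy)-6-methylbenzoic acid F5.
- Steglich coupling of F5 with 9 rejoins the route at 27.

Step 15. The TBS group may migrate from O5 to O4, or be partly lost, while the C4 phenol is activated. Either event would scramble the O4/O5 differentiation.

The fallback sets out from 24 and relies on intrinsic acidity instead. HF·pyridine gives the ring A 4,5-catechol tridepside F6. One equivalent of BnBr with Li2CO3 in DMF should then alkylate the more acidic and less hindered O4 (para to the ester), as is known for 3,4-dihydroxybenzoates. The route is rejoined at 26.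

Step 11. Acyl transfer from the hindered pyrone acid may be slow, which would allow rearrangement to the N-acylurea or attack of DMAP on the pyrone ring.

The fallback sets out from 9 and grows the pyrone on the phenol.
- Heating with 2,2,6-trimethyl-4H-1,3-dioxin-4-one in toluene at 120 °C (acetylketene trapping) gives the didepside acetoacetate F7.
- Cyclocondensation with 10, as in step 8, gives the didepside 4-hydroxy-6-methyl-2-oxo-2H-pyran-5-carboxylate F8.
- Mitsunobu benzylation, as in step 9, rejoins the route at 15.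

**Further compounds**
F1 | step 14 | benzyl 2,4-bis(benzyloxy)-6-methylbenzoate | Cc1cc(OCc2ccccc2)cc(OCc2ccccc2)c1C(=O)OCc1ccccc1
F2 | step 14 | benzyl 2,4-bis(benzyloxy)-5-bromo-6-methylbenzoate | Cc1c(Br)c(OCc2ccccc2)cc(OCc2ccccc2)c1C(=O)OCc1ccccc1
F3 | step 14 | benzyl 2,4-bis(benzyloxy)-5-hydroxy-6-methylbenzoate | Cc1c(O)c(OCc2ccccc2)cc(OCc2ccccc2)c1C(=O)OCc1ccccc1
F4 | step 14 | 2,4-bis(benzyloxy)-5-hydroxy-6-methylbenzoic acid | Cc1c(O)c(OCc2ccccc2)cc(OCc2ccccc2)c1C(=O)O
F5 | step 14 | 5-acetoxy-2,4-bis(benzyloxy)-6-methylbenzoic acid | Cc1c(OC(C)=O)c(OCc2ccccc2)cc(OCc2ccccc2)c1C(=O)O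
F6 | step 15 | ring A 4,5-catechol tridepside | Cc1c(O)c(O)cc(OCc2ccccc2)c1C(=O)Oc1cc(C)c(C(=O)Oc2cc(C)c(C(=O)OCc3ccccc3)c(OCc3ccccc3)c2)c(OCc2ccccc2)c1
F7 | step 11 | didepside acetoacetate | CC(=O)CC(=O)Oc1cc(C)c(C(=O)Oc2cc(C)c(C(=O)OCc3ccccc3)c(OCc3ccccc3)c2)c(OCc2ccccc2)c1
F8 | step 11 | didepside 4-hydroxy-6-methyl-2-oxo-2H-pyran-5-carboxylate | CC1=C(C(=O)Oc2cc(C)c(C(=O)Oc3cc(C)c(C(=O)OCc4ccccc4)c(OCc4ccccc4)c3)c(OCc3ccccc3)c2)C(O)=CC(=O)O1
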